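- Oak's target fell from 20.5% at 4.00 d to 16.5% at 8.00 d, and I built my reckoning on that loss.

| flask | substrate | remark | time |
|---|---|---|---|
| oak | 1.5 M | the very flask that is asked about, followed so far |  |
| elm | 0.75 M | run made earlier |  |
| flask | 1.5 M |  | 8.0 d |

oak run (percent of the substrate charged)

| time / d | target / % | substrate / % |
|---|---|---|
| 2.08 | 22.2 | 11.5 |
| 4.00 | 20.5 | 9.2 |
| 6.00 | 18.5 | 7.9 |
| 8.00 | 16.5 | 7.6 |

elm run (percent of the substrate charged)

| time / h | target / % | substrate / % |
|---|---|---|
| 10.0 | 21.7 | 19.9 |
| 20.0 | 23.3 | 16.6 |
| 30.0 | 23.7 | 13.5 |
| 40.0 | 23.2 | 12.7 |

(scatter of a reading: 0.3 percentage points)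

- west: change nothing and wait 8.0 d more
- south-west: at 8.0 d add substrate, 50.0% of the amount charged, then wait 8.0 d
- north: at 8.0 d take out 90% of the target then present, then wait 8.0 d

- percent here means substrate units held: one self-condensation product counts as two
- removed target is counted in
- what was read earlier has a scatter of 0.3 percentage points, one standard deviation
- steps that have been proposed: substrate <-> target; substrate <-> isomer of the product; target <-> isomer of the product; substrate <-> dormant form; 2 substrate -> self-condensation product; target -> over-reaction product
- additions bring no volume worth counting

- target, in percent of the substrate first charged, at 8.0 d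
- what to do for the largest gain in target; "none" if nothing gains more than 2 percentage points (west / south-west / north / none)
- target present, with what was taken out counted in, in percent of the substrate first charged, after west
- target present, with what was taken out counted in, in percent of the substrate first charged, after south-west

- Oak is the flask asked about, so for its target at 8.0 d I took the last reading, 16.5%, with its scatter of 0.3 percentage points.
- I looked for the crossing where making hands over to loss. Elm's target read 23.7% at 30.0 h and 23.2% at 40.0 h, a dip of 0.5 points, barely clear of the scatter. All of oak's readings fall.
- I named the drain constant λ, the logarithmic fall of target per day past that crossing: 0.0543 d⁻¹ in oak.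
- But oak's earlier stretch gave 0.0415 d⁻¹, slower. There c(target)/c(substrate) was still 1.93; it then read 2.23 at 4.00 d and 2.17 at 8.00 d. So I kept the late pair and read a pre-equilibrium drained at the rate λ.
- West then multiplies target by 0.648, giving 10.7%.
- The other options needed the pool's size, which nobody read. Running λ back to the charge gave 64.8% at 8.0 d, with target a fixed share of it.
- South-west enlarges that pool, giving 18.9%, a gain of 2.4 points, close to the 2 points margin.
- North banks 14.9% and shrinks the pool, giving 23.1%.
- Objection: self-condensation may have made the pool smaller than I assumed. With half that pool, north reached 20.6%, but south-west reached 27.2%, more, so the ranking hung on the pool's size. Elm, at half the charge, read 23.2% at 40.0 h against oak's 22.2% at 2.08 d, so I judged that cut too deep and chose north.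
- The forecast gave 16.5%, 11.2% after west and 19.2% after south-west, and chose north, holding that substrate, target, isomer of the product and dormant form “behave as one equilibrated pool, slowly drained by over-reaction”. Its west figure stood above mine.
- The flask gave 16.3%, 10.8% after west and 18.6% after south-west, and north led with 6.8 points. A neighbour charged with 0.60 M stands at 17.8%, above the high end of 16.9% that the forecast gave for this flask.

    substrate ⇌ target (K = 2.29, k = 0.105 h⁻¹)
    substrate ⇌ isomer of the product (K = 3.00, k = 0.0220 h⁻¹)
    target ⇌ isomer of the product (k = 0.0475 h⁻¹)
    substrate ⇌ dormant form (K = 1.93, k = 0.348 h⁻¹)
    2 substrate → self-condensation product (k = 0.0123 L mol⁻¹ h⁻¹)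
    target → over-reaction product (k = 0.00700 h⁻¹)

- Applied to the flask's own value, λ carries 16.3% forward to 10.6% for west. Carried back to 3.0 d, it gives 21.4%, and the flask read at that time holds 21.4%.

All runs stem from a simulated flask for an exercise, and the scatter is random.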